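The central benzene ring (chromene C4a–C5–C6–C7–C8–C8a) is a masked, symmetric 4,6‑diprenyl‑5‑arylresorcinol: C5 carries the benzofuran, C6 and C4a each carry a five‑carbon prenyl unit, C7 and C8a each carry oxygen, and the pyran is one prenyl closed onto its ortho oxygen. The ring is therefore built, not functionalised. A polyketide‑type aldol cyclodehydration of a linear 1‑(benzofuran‑2‑yl)‑1,3,5‑triketone, made from a symmetric bis‑homoprenyl 1,3‑diketone and a benzofuran‑2‑carboxylate, closes the bond between the benzofuran‑bearing carbon and a prenyl‑bearing carbon and aromatises, fixing all six substituents without regiochemical choice. One dehydrogenative prenyl‑to‑pyran closure then breaks the symmetry.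

Key step: step 5

Remark: the target has no stereogenic element (it is achiral), so nothing has to be controlled; methyl 6‑hydroxybenzofuran‑2‑carboxylate (5) is taken as a catalogue compound.

Step 1
Reactants: 1 pentane‑2,4‑dione; 2 1‑bromo‑3‑methylbut‑2‑ene (prenyl bromide)
Product: 3 8‑methylnon‑7‑ene‑2,4‑dione
Conditions: LDA (2.1 equiv), THF, 0 °C; then 2 (1.0 equiv), −78 → 0 °C; AcOH; distillation
Reagents that add atoms: none
Why: Terminal (γ) alkylation of the 1,3‑diketone dianion by the allylic bromide (SN2) at the more basic methyl carbanion; the resulting stabilised monoanion should not be alkylated further at this temperature.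

Step 2
Reactants: 3 8‑methylnon‑7‑ene‑2,4‑dione; 2 1‑bromo‑3‑methylbut‑2‑ene (prenyl bromide)
Product: 4 2,12‑dimethyltrideca‑2,11‑diene‑6,8‑dione
Conditions: LDA (2.1 equiv), THF, 0 °C; then 2 (1.0 equiv), −78 → 0 °C; AcOH
Reagents that add atoms: none
Why: Second 1,3‑diketone dianion alkylation: the second deprotonation of 3 is expected at the remaining methyl group and not at the methylene (kinetic preference for the less substituted terminus), so the second prenyl enters at the other end and the diketone comes out symmetric.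

Step 3
Reactants: 5 methyl 6‑hydroxy‑1‑benzofuran‑2‑carboxylate
Product: 6 methyl 6‑(prop‑2‑en‑1‑yloxy)‑1‑benzofuran‑2‑carboxylate
Conditions: allyl bromide, K2CO3, DMF, rt
Reagents that add atoms: allyl bromide, C=CCBr
Why: Williamson etherification of the phenol gives an ether that should survive the diketone dianion, hydroxide and DDQ and can be removed at the end under neutral Pd(0) conditions.

Step 4
Reactants: 4 2,12‑dimethyltrideca‑2,11‑diene‑6,8‑dione; 6 methyl 6‑(prop‑2‑en‑1‑yloxy)‑1‑benzofuran‑2‑carboxylate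
Product: 7 1‑[6‑(allyloxy)‑1‑benzofuran‑2‑yl]‑9‑methyl‑2‑(3‑methylbut‑2‑en‑1‑yl)dec‑8‑ene‑1,3,5‑trione
Conditions: 4 (2.2 equiv), LDA (4.4 equiv), THF, 0 °C; then 6, −78 → 0 °C; AcOH, −78 °C; used without prolonged storage
Reagents that add atoms: none
Why: Crossed Claisen acylation of the 1,3‑diketone dianion at its more basic terminal carbanion by the ester; the excess dianion takes up the acidic proton of the triketone, the symmetry of 4 makes both terminal positions equivalent, and no free LDA is present when the allyl ether is added.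

Step 5
Reactants: 7 1‑[6‑(allyloxy)‑1‑benzofuran‑2‑yl]‑9‑methyl‑2‑(3‑methylbut‑2‑en‑1‑yl)dec‑8‑ene‑1,3,5‑trione
Product: 9 5‑[6‑(allyloxy)‑1‑benzofuran‑2‑yl]‑4,6‑bis(3‑methylbut‑2‑en‑1‑yl)benzene‑1,3‑diol, via 5‑[6‑(allyloxy)‑1‑benzofuran‑2‑yl]‑5‑hydroxy‑4,6‑bis(3‑methylbut‑2‑en‑1‑yl)cyclohexane‑1,3‑dione 8 (not isolated)
Conditions: KOH (3 equiv), MeOH–H2O 4:1 (degassed), 0 → 40 °C, Ar; then 1 M HCl to pH 4
Reagents that add atoms: none
Why: Under reversible enolisation in aqueous‑alcoholic hydroxide, the enolate of the C5 ketone towards C6 (the CH2 that carries the prenyl chain) adds to the C1 aryl ketone; the β‑hydroxy dione 8 then loses water by E1cB and tautomerises to the resorcinol, an irreversible aromatisation that should drain all equilibria. The closest known reaction type is the base‑induced intramolecular aldol aromatisation of 1,3,5‑triketones (heptane‑2,4,6‑trione to orcinol) and of 3,5,7‑triketo acids to resorcinols, the laboratory counterpart of the aldol used by biphenyl synthase. The carbocycle closes in a 6‑(enolendo)‑exo‑trig mode, forming the bond between the benzofuran‑bearing carbon and one prenyl‑bearing carbon and with it the fully substituted biaryl junction. No stereocentre survives, since the centres of 7 and 8 are erased on aromatisation. The step needs chemoselectivity only: C2 or C4 as nucleophile could give only four‑membered rings, O‑cyclisation to the 4‑pyranone is reversed by hydroxide, the 2‑prenyl group disfavours the planar C1/C3 enol so that C1 stays a ketone, and the symmetric origin of the chain leaves no regiochemical alternative. The competing irreversible path is retro‑Claisen cleavage, which low temperature and exclusion of oxygen should keep down.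

Step 6
Reactants: 9 5‑[6‑(allyloxy)‑1‑benzofuran‑2‑yl]‑4,6‑bis(3‑methylbut‑2‑en‑1‑yl)benzene‑1,3‑diol
Product: 11 5‑[6‑(allyloxy)‑1‑benzofuran‑2‑yl]‑2,2‑dimethyl‑6‑(3‑methylbut‑2‑en‑1‑yl)‑2H‑chromen‑7‑ol, via 3‑[6‑(allyloxy)‑1‑benzofuran‑2‑yl]‑5‑hydroxy‑4‑(3‑methylbut‑2‑en‑1‑yl)‑2‑(3‑methylbut‑2‑en‑1‑ylidene)cyclohexa‑3,5‑dien‑1‑one 10 (not isolated)
Conditions: DDQ (1.0 equiv, slow addition), benzene, rt
Reagents that add atoms: none
Why: Dehydrogenative chromene formation from an o‑prenylphenol: DDQ abstracts a benzylic hydride to give o‑quinone methide 10, whose oxa‑6π electrocyclisation closes the 2,2‑dimethyl‑2H‑pyran, and because the two prenyl/OH pairs of 9 are equivalent either closure gives the same product.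

Step 7
Reactants: 11 5‑[6‑(allyloxy)‑1‑benzofuran‑2‑yl]‑2,2‑dimethyl‑6‑(3‑methylbut‑2‑en‑1‑yl)‑2H‑chromen‑7‑ol
Product: 12 cathafuran C, 2‑[7‑hydroxy‑2,2‑dimethyl‑6‑(3‑methylbut‑2‑en‑1‑yl)‑2H‑chromen‑5‑yl]‑1‑benzofuran‑6‑ol
Conditions: Pd(PPh3)4 (5 mol %), morpholine, THF, rt
Reagents that add atoms: none
Why: Tsuji–Trost deallylation: Pd(0) should ionise only the unhindered allyl aryl ether and morpholine traps the π‑allyl, while the C‑prenyl group, the hindered cyclic chromene ether and the free phenols are expected to be left alone under these neutral conditions.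

Compound list
1 | pentane‑2,4‑dione | CC(=O)CC(C)=O | starting material
2 | 1‑bromo‑3‑methylbut‑2‑ene (prenyl bromide) | CC(C)=CCBr | starting material
3 | 8‑methylnon‑7‑ene‑2,4‑dione | CC(=O)CC(=O)CCC=C(C)C | intermediate
4 | 2,12‑dimethyltrideca‑2,11‑diene‑6,8‑dione | CC(C)=CCCC(=O)CC(=O)CCC=C(C)C | intermediate
5 | methyl 6‑hydroxy‑1‑benzofuran‑2‑carboxylate | COC(=O)c1cc2ccc(O)cc2o1 | starting material
6 | methyl 6‑(prop‑2‑en‑1‑yloxy)‑1‑benzofuran‑2‑carboxylate | COC(=O)c1cc2ccc(OCC=C)cc2o1 | intermediate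
7 | 1‑[6‑(allyloxy)‑1‑benzofuran‑2‑yl]‑9‑methyl‑2‑(3‑methylbut‑2‑en‑1‑yl)dec‑8‑ene‑1,3,5‑trione (racemic at C2, drawn as the triketo tautomer) | CC(C)=CCCC(=O)CC(=O)C(CC=C(C)C)C(=O)c1cc2ccc(OCC=C)cc2o1 | intermediate
8 | 5‑[6‑(allyloxy)‑1‑benzofuran‑2‑yl]‑5‑hydroxy‑4,6‑bis(3‑methylbut‑2‑en‑1‑yl)cyclohexane‑1,3‑dione (mixture of diastereomers, not isolated) | CC(C)=CCC1C(=O)CC(=O)C(CC=C(C)C)C1(O)c1cc2ccc(OCC=C)cc2o1 | intermediate
9 | 5‑[6‑(allyloxy)‑1‑benzofuran‑2‑yl]‑4,6‑bis(3‑methylbut‑2‑en‑1‑yl)benzene‑1,3‑diol | CC(C)=CCc1c(O)cc(O)c(CC=C(C)C)c1-c1cc2ccc(OCC=C)cc2o1 | intermediate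
10 | 3‑[6‑(allyloxy)‑1‑benzofuran‑2‑yl]‑5‑hydroxy‑4‑(3‑methylbut‑2‑en‑1‑yl)‑2‑(3‑methylbut‑2‑en‑1‑ylidene)cyclohexa‑3,5‑dien‑1‑one (o‑quinone methide, exocyclic alkene geometry not defined, not isolated) | CC(C)=CC=C1C(=O)C=C(O)C(CC=C(C)C)=C1c1cc2ccc(OCC=C)cc2o1 | intermediate
11 | 5‑[6‑(allyloxy)‑1‑benzofuran‑2‑yl]‑2,2‑dimethyl‑6‑(3‑methylbut‑2‑en‑1‑yl)‑2H‑chromen‑7‑ol | CC(C)=CCc1c(O)cc2c(c1-c1cc3ccc(OCC=C)cc3o1)C=CC(C)(C)O2 | intermediate
12 | cathafuran C, 2‑[7‑hydroxy‑2,2‑dimethyl‑6‑(3‑methylbut‑2‑en‑1‑yl)‑2H‑chromen‑5‑yl]‑1‑benzofuran‑6‑ol (achiral) | CC(C)=CCc1c(O)cc2c(c1-c1cc3ccc(O)cc3o1)C=CC(C)(C)O2 | target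

Total step count: 7
Longest linear sequence: 6 steps (1 → 2 → 4 → 5 → 6 → 7 from compound 1; the branch from compound 5 is 3 → 4 → 5 → 6 → 7)

Steps most likely to fail

Step 5. The hindered aldol addition may be too slow, so that hydroxide‑induced retro‑Claisen cleavage of the triketone, or dehydrative O‑cyclisation to the 4‑pyranone, outruns carbocyclisation. The fallback activates the nucleophilic carbon as a β‑keto acid, so that the ring can close at near‑neutral pH where the aryl ketone is not enolised and retro‑Claisen cleavage is slow. It sets out from 7: the trianion (LDA, 3.3 equiv, THF, 0 °C) should be carboxylated at its terminal carbanion with CO2 to give 7‑[6‑(allyloxy)‑1‑benzofuran‑2‑yl]‑2,6‑bis(3‑methylbut‑2‑en‑1‑yl)‑3,5,7‑trioxoheptanoic acid F1. In aqueous KHCO3 buffer (pH 8–9, rt → 40 °C) the doubly activated C2 of F1 is expected to add to the aryl ketone, and the cyclic aldol should aromatise by loss of CO2 and water. The route is rejoined at 9.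

Step 6. The remaining prenyl/OH pair of the product is about as reactive as those of the starting diol, so over‑oxidation to the bis‑pyran and incomplete conversion may erode the mono‑cyclised material. The fallback makes a second closure impossible. It sets out from 9: mono‑silylation (TBSCl, 1.0 equiv, imidazole, CH2Cl2, 0 °C; unreacted 9 and any bis‑silyl ether are returned to 9 with TBAF) should give 5‑[6‑(allyloxy)‑1‑benzofuran‑2‑yl]‑3‑(tert‑butyldimethylsilyloxy)‑4,6‑bis(3‑methylbut‑2‑en‑1‑yl)phenol F2. DDQ can then cyclise only the prenyl group ortho to the free hydroxyl, giving the silyl ether of 11, 5‑[6‑(allyloxy)‑1‑benzofuran‑2‑yl]‑7‑(tert‑butyldimethylsilyloxy)‑2,2‑dimethyl‑6‑(3‑methylbut‑2‑en‑1‑yl)‑2H‑chromene F3. TBAF in THF should then remove the silyl group, and the route is rejoined at 11.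

Step 4. Attack of the secondary terminal carbanion on the ester may be slow, and proton transfer from the more acidic triketone to the dianion may stall conversion; the crude product may also cyclodehydrate on acidic work‑up. The fallback replaces the Claisen acylation by an aldol addition followed by oxidation, which forms no acidic product during C–C bond formation. It sets out from 6 and 4: DIBAL‑H (CH2Cl2, −78 °C) should reduce 6 to 6‑(allyloxy)‑1‑benzofuran‑2‑carbaldehyde F4. Addition of the dianion of 4 (LDA, THF, −78 °C) should give 1‑[6‑(allyloxy)‑1‑benzofuran‑2‑yl]‑1‑hydroxy‑9‑methyl‑2‑(3‑methylbut‑2‑en‑1‑yl)dec‑8‑ene‑3,5‑dione F5. Dess–Martin oxidation of the carbinol then rejoins the route at 7.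

Further compounds
F1 | step 5 | 7‑[6‑(allyloxy)‑1‑benzofuran‑2‑yl]‑2,6‑bis(3‑methylbut‑2‑en‑1‑yl)‑3,5,7‑trioxoheptanoic acid (mixture of diastereomers) | OC(=O)C(CC=C(C)C)C(=O)CC(=O)C(CC=C(C)C)C(=O)c1cc2ccc(OCC=C)cc2o1
F2 | step 6 | 5‑[6‑(allyloxy)‑1‑benzofuran‑2‑yl]‑3‑(tert‑butyldimethylsilyloxy)‑4,6‑bis(3‑methylbut‑2‑en‑1‑yl)phenol | CC(C)=CCc1c(O)cc(O[Si](C)(C)C(C)(C)C)c(CC=C(C)C)c1-c1cc2ccc(OCC=C)cc2o1
F3 | step 6 | 5‑[6‑(allyloxy)‑1‑benzofuran‑2‑yl]‑7‑(tert‑butyldimethylsilyloxy)‑2,2‑dimethyl‑6‑(3‑methylbut‑2‑en‑1‑yl)‑2H‑chromene | CC(C)=CCc1c(O[Si](C)(C)C(C)(C)C)cc2c(c1-c1cc3ccc(OCC=C)cc3o1)C=CC(C)(C)O2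
F4 | step 4 | 6‑(allyloxy)‑1‑benzofuran‑2‑carbaldehyde | O=Cc1cc2ccc(OCC=C)cc2o1
F5 | step 4 | 1‑[6‑(allyloxy)‑1‑benzofuran‑2‑yl]‑1‑hydroxy‑9‑methyl‑2‑(3‑methylbut‑2‑en‑1‑yl)dec‑8‑ene‑3,5‑dione (mixture of diastereomers) | CC(C)=CCCC(=O)CC(=O)C(CC=C(C)C)C(O)c1cc2ccc(OCC=C)cc2o1
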